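All runs come from a simulation with constants of no real substance; scatter was added.

| flask | solid substrate | reagent | remark | time |
|---|---|---|---|---|
| alder | 0.017 M | 0.35 equiv | run made earlier |  |
| elm | 0.017 M | 1.4 equiv | run made earlier |  |
| ash | 0.026 M | 0.70 equiv | run made earlier |  |
| flask | 0.017 M | 0.700 equiv |  | 25 h |

| run | time / h | target / % | solid product / % |
|---|---|---|---|
| alder | 3.00 | 2.0 | 0 |
| alder | 6.00 | 4.6 | 0.1 |
| alder | 10.0 | 7.2 | 0 |
| alder | 12.0 | 7.8 | 0.2 |
| alder | 15.0 | 9.6 | 0.3 |
| alder | 20.0 | 11.4 | 0 |
| elm | 1.33 | 4.1 | 0.1 |
| elm | 4.00 | 12.2 | 0.4 |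
| elm | 8.00 | 22.7 | 0 |
| elm | 10.0 | 27.7 | 0.4 |
| elm | 15.0 | 38.3 | 0 |
| elm | 20.0 | 46.5 | 0.3 |
| ash | 2.00 | 2.6 | 0.2 |
| ash | 5.00 | 7.8 | 0.5 |
| ash | 10.0 | 13.9 | 0.1 |
| ash | 15.0 | 19.3 | 0.5 |
| ash | 20.0 | 23.2 | 0.2 |

(readings scatter by 0.3 percentage points)

- amounts and yields of target count solid product too
- given per volume of solution although it is solid: solid substrate, solid product
- at the start none of the solid substrate is in solution
- dissolved substrate means what is dissolved; the solid is not counted in it

1. target and solid product together at 25 h, in percent of the solid substrate charged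
2. concentration of dissolved substrate in solution at 25 h, in percent of saturation

1. Count the reagent. At 15.0 h the earlier runs average 0.275 of target per equivalent of reagent charged, a figure called here the reagent yield.

2. The readings seem to disagree. At that time alder holds 9.6% of target, elm 38.3% and ash 19.3%. Ash also carries more solid substrate than alder, yet its reagent yield matches alder's.

3. Following one reagent molecule clears this up. Its chance per hour of becoming target depends on the dissolved substrate it meets. Equal reagent yields in ash and alder therefore point to one dissolved level despite the different loadings, which makes the reagent's loss pseudo-first-order.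

4. The reagent yield averages 0.201 at 10.0 h and 0.330 at 20.0 h. Letting each step shrink by the ratio of the last two gives 0.371 at 25 h, so this reckoning puts the flask at 26.0%.

5. The forecast stands higher, at 26.5%, and gives 98.5% of saturation: “which suggests solution stays near saturation”.

    solid substrate ⇌ dissolved substrate, rate k1*(cs1 - [dissolved substrate]) while solid is left; crystals form when [dissolved substrate] > cs1 (solubility = 0.680 mM, k = 30.2 h⁻¹)
    dissolved substrate + reagent → target (k = 35.3 L mol⁻¹ h⁻¹)
    dissolved substrate + target → side product (k = 16.1 L mol⁻¹ h⁻¹)
    solid product ⇌ target, rate k4*(cs4 - [target]) while solid is left; crystals form when [target] > cs4 (solubility = 7.80 mM, k = 33.1 h⁻¹)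

The flask gives 27.1% with dissolved substrate at 99.0% of saturation, a reagent yield of 0.386 against the reckoned 0.371. Read at 15 h, the same flask holds 19.2%, and the reagent yield from the earlier runs gives 19.2%. At 10.2 h in the flask, dissolved substrate goes to the reagent path 8.5 times as fast as to the path with target, a chance of 89.5% at that fork. At 25.0 h the flask still makes dissolved target faster than it uses it, by a factor of 3.14.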